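(Readings and results were computed on assumed constants, and the scatter is random.)

Every J made costs one L, so J and the L still free can sum to no more than the L charged. In the epsilon flask L is the limiting reagent, at 0.400 M against 2.40 M of Q, so J cannot pass 16.7% of the Q charged.

| flask | Q | L | time |
|---|---|---|---|
| gamma | 0.800 M | 1.20 M |  |
| alpha | 0.800 M | 0.600 M |  |
| delta | 1.60 M | 1.20 M |  |
| epsilon | 2.40 M | 0.400 M | 11 h |

| run | time / h | [J] / M |
|---|---|---|
| gamma run | 0.39 | 0.033 |
| gamma run | 1.2 | 0.082 |
| gamma run | 2.3 | 0.121 |
| gamma run | 3.6 | 0.155 |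
| gamma run | 5.2 | 0.167 |
| gamma run | 6.9 | 0.181 |
| gamma run | 8.9 | 0.192 |
| gamma run | 11 | 0.188 |
| alpha run | 0.39 | 0.015 |
| alpha run | 1.2 | 0.041 |
| alpha run | 2.3 | 0.066 |
| alpha run | 3.6 | 0.087 |
| alpha run | 5.2 | 0.096 |
| alpha run | 6.9 | 0.104 |
| alpha run | 8.9 | 0.102 |
| alpha run | 11 | 0.108 |
| delta run | 0.39 | 0.051 |
| delta run | 1.2 | 0.142 |
| delta run | 2.3 | 0.206 |
| delta run | 3.6 | 0.258 |
| delta run | 5.2 | 0.278 |
| delta run | 6.9 | 0.296 |
| delta run | 8.9 | 0.300 |
| delta run | 11 | 0.310 |

(scatter of a reading: 0.004 M)

- Overall: Q + L -> J.
- Constant volume, constant temperature.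
- An order is taken over about fifteen percent of the charge, up and down.

- apparent order in [Q] of the starting rate, round the charge of the gamma run (the rate where two percent of its Q have turned into J) (one fixed amount of J, the same in the runs compared)
- apparent order in [L] of the starting rate, round the charge of the gamma run (the rate where two percent of its Q have turned into J)
- J in the epsilon run at 11 h, as a share of the Q charged

That ceiling is loose. The gamma run read 0.192 M and then 0.188 M, and that last reading is 15.7% of its L. I took the levelling as a finished race: L ends either as J or elsewhere. My measure was the odds per molar of Q charged, a selectivity factor: last J, over L charged minus that J, over Q charged. For the gamma run this is 0.232 M⁻¹, for the alpha run 0.274 M⁻¹ and for the delta run 0.218 M⁻¹.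

For a working floor, an estimate and no strict bound, I noted that the last delta reading stood at 25.8% of its L, more than the gamma share. Epsilon has more Q and less L than delta, so I carried that share over, which gives 4.31% of the Q charged. For a working ceiling, again an estimate, I used the alpha odds, the highest of the three as read, which give 6.62%. The gamma odds gave me 5.96%.

The forecast said 5.5%, inside my bracket but lower than my figure, with orders 0.8 in Q and 1 in L: “I expect about 0.133 M, or 5.5%.”

The flask gave 6.17%, inside my bracket, with orders 1.1 in Q and 1.1 in L.

Q + L → J (0.09072 M⁻¹ h⁻¹); J + L → Z (0.05580 M⁻¹ h⁻¹); L → Qa (0.1886 h⁻¹); 2 Q → Jy (0.06120 M⁻¹ h⁻¹) With the same amount of J made, the delta run's rate stood at 2.1 times the gamma run's. The epsilon result makes its odds per molar 0.245 M⁻¹, above the gamma 0.232 M⁻¹ and below the alpha 0.274 M⁻¹. Put on the gamma charge, those epsilon odds give 0.197 M of J, against a last reading of 0.188 M.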